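**Strategy.** Ring B of the target (C5–C10) carries the C10 methyl, the C6 oxygen and the C7 isopropyl group in the same arrangement as piperitone, and ring A is attached to it through two vicinal, mutually trans bonds, C1–C10 and C4–C5. Both bonds are therefore forged in one flask on (S)-piperitone, a cyclohexenone that already holds the C7 stereocentre: Lewis-acid conjugate allylation at C10 gives a titanium enolate that is captured at C5 by acrolein, fixing C10 and C5 relative to C7. The enone is made from (−)-menthone. Afterwards ring A is closed by metathesis at C2–C3, C1 is oxidised via an ene-dione, C15 is added by methylenation and the orthoester cage is closed last.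

Key step: step 3

**Remarks on the chemistry**

- a) Eudesmane numbering is used for every compound, the monocyclic ones included (C6 = carbonyl carbon of menthone, C7 = isopropyl-bearing carbon, C10 = methyl-bearing carbon, C5 = ring carbon between C6 and C10). The name serves only as a numbering scheme; compounds 9–14 lack C15 and are called 15-noreudesmanes.
- b) β is the face that carries H-5 and the isopropyl group; α is the face of the C10 methyl group (C14). Every bicyclic compound is a trans-decalin with 5β-H, 7β-isopropyl and 10α-methyl.
- c) Assumption: the (−)-menthone is free of isomenthone, because the C7 epimer would end up as the enantiomeric enone.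
- d) Assumption: triethyl orthoacrylate and iodobenzene are purchased.
- e) The later sequence was planned around three points: C6 is reduced on the rigid decalin under thermodynamic control; C1 is oxidised only after C4 has become a carbonyl, so that no second allylic C–H competes; and the cage is closed by orthoester exchange.

**Route**

Step 1
Reactants: 1 (−)-menthone
Product: 3 trimethyl{[(3R,6S)-3-methyl-6-(propan-2-yl)cyclohex-1-en-1-yl]oxy}silane, via lithium enolate 2 (not isolated)
Conditions: LDA, THF, −78 °C; Me3SiCl, −78 °C to rt
Reagents that add atoms: chlorotrimethylsilane, C[Si](C)(C)Cl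
Why: Kinetic deprotonation with LDA removes a proton from the unhindered C5 methylene and not from the isopropyl-bearing methine C7, and O-silylation of enolate 2 (kinetic enolate silylation) gives the less substituted silyl enol ether with C7 untouched.

Step 2
Reactants: 3 silyl enol ether
Product: 4 (S)-piperitone, (6S)-3-methyl-6-(propan-2-yl)cyclohex-2-en-1-one
Conditions: Pd(OAc)2 (10 mol %), O2 (1 atm), DMSO, rt
Reagents that add atoms: none
Why: Saegusa–Ito oxidation: the palladium enolate formed at C5 loses H-10, its only β-hydrogen, to give the C5=C10 enone under neutral conditions that should not epimerise C7.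

Step 3
Reactants: 4 (S)-piperitone; 5 allyltrimethylsilane; 6 acrolein
Product: 8 (2S,3R,6S)-2-(1-hydroxyprop-2-en-1-yl)-3-methyl-6-(propan-2-yl)-3-(prop-2-en-1-yl)cyclohexan-1-one (both carbinol epimers), via trichlorotitanium enolate 7 (not isolated)
Conditions: TiCl4 (1.1 equiv), CH2Cl2, −78 °C; then 5, −78 to −40 °C; then 6, −78 °C; sat. aq. NaHCO3
Reagents that add atoms: none
Why: TiCl4 activates the enone carbonyl, the allylsilane attacks C10 through its γ-carbon and loss of Me3SiCl leaves trichlorotitanium enolate 7, which can only be the C5=C6 regioisomer, so that C7 is never deprotonated; the enolate then adds 1,2 to acrolein in a titanium aldol reaction. The closest known reaction type is the Hosomi–Sakurai conjugate allylation of β,β-disubstituted cyclohexenones with in situ aldehyde trapping of the titanium enolate. No ring is closed in this step. C10 is controlled by the C7 isopropyl group, which sits pseudo-equatorial in the enone half-chair so that the stereoelectronically preferred axial attack places the allyl group cis to it and C14 trans; C5 is controlled by the new axial allyl group on the neighbouring C10, acrolein entering anti to it, which makes the C1 and C4 chains trans, while C4 is left uncontrolled because it becomes a carbonyl later. The step needs face selectivity at C10 (the weaker element, because an α′ substituent biases the half-chair only moderately), anti selectivity at C5, reaction at C5 only and 1,2- rather than 1,4-addition to acrolein; the last two should be secured by the regiospecific, hard titanium enolate at −78 °C.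

Step 4
Reactants: 8 allyl/hydroxyallyl ketone
Product: 9 4ξ-hydroxy-15-noreudesm-2-en-6-one
Conditions: second-generation Grubbs catalyst (H2IMes)(PCy3)Cl2Ru=CHPh (5 mol %), CH2Cl2 (5 mM), 40 °C
Reagents that add atoms: none
Why: Ring-closing metathesis joins the allyl and vinyl carbinol termini at C2=C3 with loss of ethylene, and the trans relationship of the two chains should give the trans-decalin while the ruthenium carbene tolerates the free alcohol and the ketone.

Step 5
Reactants: 9 hydroxy ketone
Product: 10 15-noreudesm-2-ene-4ξ,6β-diol
Conditions: Li, NH3(l)/THF, EtOH, −78 °C; NH4Cl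
Reagents that add atoms: none
Why: Dissolving-metal reduction of the ketone should give the thermodynamically preferred equatorial 6β-alcohol, because the axial 6α-epimer would be syn-axial to the C10 methyl group, while the isolated alkene and the allylic alkoxide are inert and fast electron transfer should pre-empt enolisation at C5 or C7.

Step 6
Reactants: 10 diol
Product: 11 6β-hydroxy-15-noreudesm-2-en-4-one
Conditions: activated MnO2 (excess), CH2Cl2, rt
Reagents that add atoms: none
Why: Allylic alcohol oxidation with MnO2 converts both C4 epimers into one enone and leaves the saturated 6-hydroxyl alone.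

Step 7
Reactants: 11 hydroxy enone
Product: 12 6β-(triethylsilyloxy)-15-noreudesm-2-en-4-one
Conditions: Et3SiOTf, 2,6-lutidine, CH2Cl2, −78 to 0 °C
Reagents that add atoms: triethylsilyl trifluoromethanesulfonate, CC[Si](CC)(CC)OS(=O)(=O)C(F)(F)F
Why: Silyl ether protection with the silyl triflate and a hindered base should cap the crowded secondary 6-hydroxyl before the oxidation and olefination steps.

Step 8
Reactants: 12 silyloxy enone
Product: 13 6β-(triethylsilyloxy)-15-noreudesm-2-ene-1,4-dione
Conditions: Rh2(cap)4 (1 mol %), t-BuOOH (70% aq., 5 equiv), ClCH2CH2Cl, 40 °C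
Reagents that add atoms: tert-butyl hydroperoxide, CC(C)(C)OO
Why: Allylic (γ) C–H oxidation of an enone to an ene-dione by tert-butylperoxy radicals under dirhodium caprolactamate catalysis can only occur at C1, the single allylic methylene, and has the oxidation of isophorone to ketoisophorone as a model for a γ-methylene next to a quaternary carbon.

Step 9
Reactants: 13 ene-dione
Product: 14 6β-(triethylsilyloxy)-15-noreudesmane-1,4-dione
Conditions: H2 (1 atm), Pd/C, EtOAc, rt
Reagents that add atoms: none
Why: Catalytic hydrogenation should reduce the electron-poor C2=C3 bond of the ene-dione and leave both ketones and the silyl ether unchanged.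

Step 10
Reactants: 14 1,4-diketone
Product: 15 6β-(triethylsilyloxy)eudesm-4(15)-en-1-one
Conditions: Ph3PCH3Br (1.3 equiv), KHMDS (1.2 equiv), THF, −78 to 0 °C
Reagents that add atoms: methyltriphenylphosphonium bromide, C[P+](c1ccccc1)(c1ccccc1)c1ccccc1.[Br-]
Why: Wittig methylenation with a small excess of ylide at low temperature should take place at C4, whose α-carbon C5 is tertiary, in preference to C1, which is shielded by the quaternary C10.

Step 11
Reactants: 15 methylene ketone
Product: 17 eudesm-4(15)-ene-1α,6β-diol, via triethylsilyl-protected 1α-alcohol 16 (not isolated)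
Conditions: NaBH4, MeOH, 0 °C; then 1 M aq. HCl, rt
Reagents that add atoms: none
Why: Borohydride reduction by axial hydride attack on the β face of C1, anti to the axial C10 methyl group, should give the equatorial 1α-alcohol, and acidifying the methanolic mixture then removes the silyl ether (acidic desilylation).

Step 12
Reactants: 17 diol
Product: 18 eudesmane-1α,4β,6β,15-tetraol
Conditions: OsO4 (2 mol %), NMO, acetone/H2O, rt
Reagents that add atoms: osmium tetroxide, O=[Os](=O)(=O)=O; N-methylmorpholine N-oxide, C[N+]1([O-])CCOCC1; water, O
Why: Catalytic osmium tetroxide syn-dihydroxylation should attack the exocyclic alkene from the β face, away from the syn-axial C10 methyl group, which sets C4 with O4 β and C15 α.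

Step 13
Reactants: 19 iodobenzene; 20 triethyl orthoacrylate
Product: 21 triethyl (E)-orthocinnamate, (E)-(3,3,3-triethoxyprop-1-en-1-yl)benzene
Conditions: Pd(OAc)2 (3 mol %), Bu4NCl, K2CO3, DMF, 80 °C
Reagents that add atoms: none
Why: Mizoroki–Heck arylation places the phenyl group on the terminal alkene carbon, and syn β-hydride elimination, possible only towards the benzylic carbon, should give the (E)-styryl orthoester under basic conditions that the orthoester survives.

Step 14
Reactants: 18 tetraol; 21 triethyl (E)-orthocinnamate (1.1 equiv)
Product: 22 target orthoester (CNP0190302.1)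
Conditions: CSA (5 mol %), CH2Cl2, 4 Å MS, rt; Et3N
Reagents that add atoms: none
Why: Acid-catalysed orthoester exchange lets the primary 15-OH, the tertiary 4β-OH and the neighbouring equatorial 6β-OH displace three ethanol molecules and close the 2,7,8-trioxabicyclo[3.2.1]octane cage, whose orthoester carbon configuration is dictated by the triol geometry, while the remote 1α-OH cannot take part.

**Compound list**

1 | (−)-menthone, (2S,5R)-5-methyl-2-(propan-2-yl)cyclohexan-1-one | CC(C)[C@@H]1CC[C@@H](C)CC1=O | starting material
2 | lithium (3R,6S)-3-methyl-6-(propan-2-yl)cyclohex-1-en-1-olate | CC(C)[C@@H]1CC[C@@H](C)C=C1O[Li] | intermediate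
3 | trimethyl{[(3R,6S)-3-methyl-6-(propan-2-yl)cyclohex-1-en-1-yl]oxy}silane | CC(C)[C@@H]1CC[C@@H](C)C=C1O[Si](C)(C)C | intermediate
4 | (S)-piperitone, (6S)-3-methyl-6-(propan-2-yl)cyclohex-2-en-1-one | CC(C)[C@@H]1CCC(C)=CC1=O | intermediate
5 | allyltrimethylsilane | C=CC[Si](C)(C)C | starting material
6 | acrolein | C=CC=O | starting material
7 | trichloro{[(3R,6S)-3-methyl-6-(propan-2-yl)-3-(prop-2-en-1-yl)cyclohex-1-en-1-yl]oxy}titanium | CC(C)[C@@H]1CC[C@](C)(CC=C)C=C1O[Ti](Cl)(Cl)Cl | intermediate
8 | (2S,3R,6S)-2-(1-hydroxyprop-2-en-1-yl)-3-methyl-6-(propan-2-yl)-3-(prop-2-en-1-yl)cyclohexan-1-one, carbinol epimers | CC(C)[C@@H]1CC[C@](C)(CC=C)[C@@H](C(O)C=C)C1=O | intermediate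
9 | 4ξ-hydroxy-15-noreudesm-2-en-6-one (5β-H, 7β-isopropyl, 10α-methyl) | CC(C)[C@@H]1CC[C@]2(C)CC=CC(O)[C@H]2C1=O | intermediate
10 | 15-noreudesm-2-ene-4ξ,6β-diol | CC(C)[C@@H]1CC[C@]2(C)CC=CC(O)[C@H]2[C@@H]1O | intermediate
11 | 6β-hydroxy-15-noreudesm-2-en-4-one | CC(C)[C@@H]1CC[C@]2(C)CC=CC(=O)[C@H]2[C@@H]1O | intermediate
12 | 6β-(triethylsilyloxy)-15-noreudesm-2-en-4-one | CC(C)[C@@H]1CC[C@]2(C)CC=CC(=O)[C@H]2[C@@H]1O[Si](CC)(CC)CC | intermediate
13 | 6β-(triethylsilyloxy)-15-noreudesm-2-ene-1,4-dione | CC(C)[C@@H]1CC[C@]2(C)C(=O)C=CC(=O)[C@H]2[C@@H]1O[Si](CC)(CC)CC | intermediate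
14 | 6β-(triethylsilyloxy)-15-noreudesmane-1,4-dione | CC(C)[C@@H]1CC[C@]2(C)C(=O)CCC(=O)[C@H]2[C@@H]1O[Si](CC)(CC)CC | intermediate
15 | 6β-(triethylsilyloxy)eudesm-4(15)-en-1-one | CC(C)[C@@H]1CC[C@]2(C)C(=O)CCC(=C)[C@H]2[C@@H]1O[Si](CC)(CC)CC | intermediate
16 | 6β-(triethylsilyloxy)eudesm-4(15)-en-1α-ol | CC(C)[C@@H]1CC[C@]2(C)[C@@H](O)CCC(=C)[C@H]2[C@@H]1O[Si](CC)(CC)CC | intermediate
17 | eudesm-4(15)-ene-1α,6β-diol | CC(C)[C@@H]1CC[C@]2(C)[C@@H](O)CCC(=C)[C@H]2[C@@H]1O | intermediate
18 | eudesmane-1α,4β,6β,15-tetraol | CC(C)[C@@H]1CC[C@]2(C)[C@@H](O)CC[C@@](O)(CO)[C@H]2[C@@H]1O | intermediate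
19 | iodobenzene | Ic1ccccc1 | starting material
20 | triethyl orthoacrylate, 3,3,3-triethoxyprop-1-ene | C=CC(OCC)(OCC)OCC | starting material
21 | triethyl (E)-orthocinnamate | CCOC(OCC)(OCC)/C=C/c1ccccc1 | intermediate
22 | 1α-hydroxyeudesmane 4β,6β,15-orthocinnamate (E), CNP0190302.1 | CC(C)[C@@H]1CC[C@@]2(C)[C@@H]3[C@@H]1O[C@]1(/C=C/c4ccccc4)OC[C@@]3(CC[C@@H]2O)O1 | target

**Step count and risks**

Total step count: 14. Longest linear sequence: 13 (steps 1–12 and 14; step 13 is a one-step side branch).

Steps most likely to fail:

1. Step 3. Facial discrimination at C10 may be poor, because the isopropyl group steers the half-chair only moderately. The titanium enolate may also be lost through acrolein polymerisation or TiCl4-induced dehydration of the aldol. Fallback: the two bond formations are separated. Starting from 4, the conjugate allylation with 5 and TiCl4 is run alone and quenched to (2S,5R)-5-methyl-2-(propan-2-yl)-5-(prop-2-en-1-yl)cyclohexan-1-one F1, on which the C10 epimers can be separated as simple ketones. Kinetic deprotonation of F1 with LDA at −78 °C (C5 methylene in preference to the C7 methine) and lithium aldol addition to acrolein, anti to the allyl group, then comes back to the route at 8.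

2. Step 5. Stereocontrol at C6 may be eroded if protonation is not thermodynamic, and the basic medium may cause C5 or C7 epimerisation or retro-aldol cleavage before the ketone is consumed. Fallback: the ketone is reduced kinetically before the ring is closed. Starting from 8, LiBH(s-Bu)3 in THF at −78 °C should attack C6 from the α face, the equatorial direction of the conformer with both chains axial and isopropyl equatorial. This gives the monocyclic 6β-alcohol F2 (hydroxyl cis to isopropyl, trans to the C5 chain). Ring-closing metathesis of F2 with the same ruthenium catalyst comes back to the route at 10.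

3. Step 10. The ylide may not discriminate cleanly between the C4 and C1 carbonyl groups (methylenation at C1 or at both), and its basicity may epimerise C5. Fallback: the two oxygens are differentiated by construction. Starting from 12, t-BuMe2SiOTf and Et3N give the extended silyl dienol ether F3 (C1=C2, C3=C4). Oxidation with mCPBA (vinylogous Rubottom oxidation) gives the 1-hydroxy enone F4. Hydrogenation over Pd/C gives the hydroxy ketone F5, and Wittig methylenation of its only ketone gives F6. Dess–Martin oxidation of the C1 alcohol, whatever its configuration, comes back to the route at 15.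

**Further compounds**

F1 | step 3 | (2S,5R)-5-methyl-2-(propan-2-yl)-5-(prop-2-en-1-yl)cyclohexan-1-one | CC(C)[C@@H]1CC[C@](C)(CC=C)CC1=O
F2 | step 5 | 6β-alcohol of 8, monocyclic diol with both carbinol epimers at C4 | CC(C)[C@@H]1CC[C@](C)(CC=C)[C@@H](C(O)C=C)[C@@H]1O
F3 | step 10 | 4-(tert-butyldimethylsilyloxy)-6β-(triethylsilyloxy)-15-noreudesma-1,3-diene | CC(C)[C@@H]1CC[C@]2(C)C=CC=C(O[Si](C)(C)C(C)(C)C)[C@H]2[C@@H]1O[Si](CC)(CC)CC
F4 | step 10 | 1ξ-hydroxy-6β-(triethylsilyloxy)-15-noreudesm-2-en-4-one | CC(C)[C@@H]1CC[C@]2(C)C(O)C=CC(=O)[C@H]2[C@@H]1O[Si](CC)(CC)CC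
F5 | step 10 | 1ξ-hydroxy-6β-(triethylsilyloxy)-15-noreudesman-4-one | CC(C)[C@@H]1CC[C@]2(C)C(O)CCC(=O)[C@H]2[C@@H]1O[Si](CC)(CC)CC
F6 | step 10 | 6β-(triethylsilyloxy)eudesm-4(15)-en-1ξ-ol | CC(C)[C@@H]1CC[C@]2(C)C(O)CCC(=C)[C@H]2[C@@H]1O[Si](CC)(CC)CC
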